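Compound numbers are those of the step list. Positions follow the natural-product numbering: C1 is the benzylic CH2, C2–C7 are ring A (methylene C20 on C3, bromine on C6, methyl on C7), C8–C15 the chain (epoxide at C10–C11, ester oxygen on C14, carbinol C15), and C1′ (carboxyl) to C5′ (bearing C1) the arene.

## The problem

Bromophycolide F is a 15-membered benzoate macrolide in which a 4-hydroxybenzoate is tied to a diterpene chain twice: through the ester oxygen on C14 and through the benzylic methylene C1, which links aryl carbon C5′ to C2 of a bromocyclohexane (ring A). Ring A holds three contiguous stereocentres (C2, C6 with equatorial bromine, quaternary C7) and an exocyclic methylene on C3. C6 and C7 can be set together by anti addition across an (E)-alkene. C7 can then steer C2, and C2 is also correctable by equilibration whenever C3 is a carbonyl. The (10S,11S)-epoxide and the (14S)-carbinol are too remote from ring A and from each other for relay, so each needs reagent control. Several groups limit the choice of reagents: the neopentyl secondary bromide (hydride, radicals, low-valent metals), the trisubstituted epoxide with the C15 alcohol placed to open it under acid, the exocyclic alkene (acid isomerization), the aryl ester and the phenol. The feature that opens the chosen route is that C1 is an unactivated CH2 between an sp2 carbon and the stereocentre C2, while the neighbouring C3 carries a methylene that is the olefination product of a ketone. C1=C2 can therefore start as an exocyclic alkene beside a C3 ketal; hydroboration then places boron on C1 and hydrogen on C2, and the C1–C5′ bond closes the macrocycle by sp3–sp2 coupling at an unhindered primary carbon.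

## Retrosynthesis

**Late oxidation state.** The epoxide is removed first (32 to alkene 31), because it would not survive the acid needed for deprotection. The C3 methylene is then cut to ketone 30, which gives C2 a chance to equilibrate and is the function that must be masked during the key step. Ketone 30 comes from macrocycle 29 by hydrolysis of the C3 ketal and the aryl methoxymethyl ether. Asked of the forward steps: an epoxidation that chooses C10=C11 over C3=C20 and the correct face, and a methylenation that leaves the benzoate alone.

**C1–C5′ (key cut).** Macrocycle 29 is opened between C1 and C5′, with C2–H removed, to give aryl iodide 27 through alkylborane 28. The neighbouring cuts are weaker: lactonization would have to close the ring at the hindered C14 hydroxyl, and a C1–C2 cut would ask the ring closure to form a bond at C2, next to the quaternary C7. The chosen cut closes at a primary carbon, sets C2 in the same operation, and leaves the ester to be made intermolecularly. The precursor is acyclic apart from ring A and the arene is a commercial iodophenol. Asked of the forward step: hydroboration of the 1,1-disubstituted alkene only, from the face anti to the C7 methyl, and coupling that beats oligomerization.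

**Ester C–O.** Ester 27 is cut to diol 23 and acid 26; only the secondary C14 hydroxyl should acylate. Acid 26 comes from methyl 4-hydroxy-3-iodobenzoate 24 through ether 25.

**C14 and C12–C13.** Diol 23 is traced through silyl ether 22 to ketone 21 (C14 set by catalytic asymmetric reduction). Ketone 21 is cut at C12–C13 into allylic bromide 17 and the enolate 20 of silyloxy ketone 19, the trimethylsilyl ether of commercial 3-hydroxy-3-methylbutan-2-one 18. The alternative, a prenyl unit followed by dihydroxylation, would have to distinguish the C14=C15 alkene from C10=C11; here C14 is created at a carbonyl with no competitor. Bromide 17 comes from alcohol 15 (via mesylate 16) and enoate 14.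

**C3 ketal and C1.** Ketal 14 comes from racemic enone 13 and (2R,3R)-butane-2,3-diol. The C2-symmetric diol adds no stereocentre and turns the two enantiomers of 13 into separable diastereomers, so protection and resolution are one step; 14 is the diastereomer with the (6S,7S) ring. Enone 13 is cut at C1=C2 to keto ester 11 (via keto acid 12): the carboxyl group fixes the site of methylenation at the hindered C2 and then leaves as CO2.

**Ring A.** Keto ester 11 is cut at C2–C7 and C6–Br to acyclic keto ester 10, a bromonium cyclization ended by the keto ester enol. This sets the bromine cis to the C7 methyl from the (6E)-alkene. The conjugated ester on C11 makes C10=C11 electron-poor, so only C6=C7 takes up Br+; this is why the chain is carried as an enoate at this stage. The product is racemic, which the ketal step answers.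

**Chain.** Keto ester 10 is cut at C4–C5 into allyl acetoacetate 8 (as dianion 9) and bromide 7. Bromide 7 comes from alcohol 6 and acetate 5; 5 is cut at C10=C11 into aldehyde 3 and stabilized ylide 4; aldehyde 3 is the ozonolysis product (via ozonide 2) of geranyl acetate 1, which supplies C5–C10 with the (6E)-alkene in place.

## Roads not taken

**Alternative 1:** Transannular bromonium cyclization. The cut is C2–C7 and C6–Br in acetonide A2, leading back to the 19-membered macrolactone A1 with C2=C3 and C6=C7 alkenes. In the forward direction Et2SBr·SbCl5Br would deliver Br+ to C6=C7, C2 would attack C7 across the ring, and C20 would lose a proton.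
- Merits: one step makes ring A, the bromide, C2, C6, C7 and the exocyclic alkene and contracts the ring; no methylenation, no resolution if the macrocycle relays its stereochemistry, and clearly fewer steps.
- Weak points: A1 has two trisubstituted alkenes of similar nucleophilicity; the C3 cation can lose a proton toward C20, C4 or C2; the face of bromonium formation is governed only by the conformation of a flexible 19-membered ring with remote stereocentres; the arene can act as a competing terminator.
- Comparison: this road is shorter and in principle needs no resolution. The chosen plan sets against it that each selectivity has a known controlling element: one electron-rich alkene at the bromination stage, a carbon terminator with no alternative, and a methylene position fixed by a carbonyl. The cost is a resolution and more steps.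

**Alternative 2:** Coumalate–siloxyalkyne Diels–Alder. The cut is C3′–C4′ and C5′–C6′ of the arene in bis-silyl ether A4, giving coumalate/siloxyalkyne A3. Heating at high dilution would effect intramolecular inverse-demand [4+2] cycloaddition and loss of CO2.
- Merits: arene and macrocycle form together, the conditions are neutral and metal-free, and the epoxide and methylene can already be present, so only desilylation follows. The endgame is milder than the chosen one, which needs acid, methylenation and a late epoxidation.
- Weak points: ring A must already carry C1 and the C2 stereocentre, made separately; siloxyalkynes and coumalates are sensitive and must be installed late on a fragment holding a bromide and an epoxide; the cycloaddition must reach a bridged transition state across 15 atoms at temperatures where the bromide and epoxide are at risk.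
- Comparison: this road builds more in the key step and finishes closer to the target. The chosen plan offers a commercial arene, C2 set within the key step, and a ring closure with a broad macrocyclization record.

**Alternative 3:** o-Quinone methide Michael macrocyclization. The cut is C1–C2 in keto ester A6, giving seco compound A5 with a 2-(acetoxymethyl)phenol and the ring A β-keto allyl ester. Cs2CO3 would generate the quinone methide and the C2 enolate would add to C1.
- Merits: the keto ester from the bromocyclization is used directly (no ketal, no hydroboration), the epoxide is installed before ring closure, and decarboxylation afterwards sets C2 thermodynamically. It is probably several steps shorter and avoids the late epoxidation question.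
- Weak points: the ring closure must create a quaternary carbon next to quaternary C7; β-dicarbonyls often add to quinone methides through oxygen or by [4+2] to give chroman ketals; an untrapped quinone methide oligomerizes; the epoxide must then survive decarboxylation and methylenation.
- Comparison: the chosen plan is longer but closes the ring at a primary carbon, and C2 can be controlled twice, kinetically in the hydroboration and thermodynamically at the ketone.

Key step: step 17

Assumption: the dioxirane from the L-fructose-derived ketone gives (S,S)-epoxides from (E)-trisubstituted alkenes, the mirror image of the D-fructose-derived catalyst.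
Assumption: compounds 11–13 are racemic; their SMILES show the enantiomer that is carried on after step 8.

## Steps

Step 1
Reactants: 1 geranyl acetate
Product: 3 (2E)-3-methyl-6-oxohex-2-en-1-yl acetate, via secondary ozonide 2 (not isolated)
Conditions: O3, CH2Cl2, pyridine (cat.), −78 °C; then Me2S, −78 °C to rt
Reagents that add atoms: ozone, [O-][O+]=O
Why: Chemoselective ozonolysis: the allylic acetate lowers the electron density of the 2,3-alkene, so ozone cleaves the remote isopropylidene alkene, and Me2S reduces the ozonide to the aldehyde.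

Step 2
Reactants: 3 (2E)-3-methyl-6-oxohex-2-en-1-yl acetate; 4 ethyl 2-(triphenylphosphoranylidene)propanoate
Product: 5 ethyl (2E,6E)-8-acetoxy-2,6-dimethylocta-2,6-dienoate
Conditions: CH2Cl2, rt
Reagents that add atoms: none
Why: Wittig olefination with a stabilized ylide, which should give the (E)-trisubstituted enoate (future C10=C11 with its methyl and C12).

Step 3
Reactants: 5 ethyl (2E,6E)-8-acetoxy-2,6-dimethylocta-2,6-dienoate
Product: 6 ethyl (2E,6E)-8-hydroxy-2,6-dimethylocta-2,6-dienoate
Conditions: K2CO3 (cat.), EtOH, 0 °C to rt
Reagents that add atoms: none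
Why: Base-catalysed transesterification frees the allylic alcohol; ethanol matches the ethyl ester, and the trisubstituted enoate does not add alkoxide.

Step 4
Reactants: 6 ethyl (2E,6E)-8-hydroxy-2,6-dimethylocta-2,6-dienoate
Product: 7 ethyl (2E,6E)-8-bromo-2,6-dimethylocta-2,6-dienoate
Conditions: CBr4, PPh3, CH2Cl2, 0 °C
Reagents that add atoms: carbon tetrabromide, BrC(Br)(Br)Br
Why: Appel reaction; SN2 displacement of the alkoxyphosphonium at the primary allylic carbon without transposition, and the bromide is used directly.

Step 5
Reactants: 8 allyl acetoacetate; 7 ethyl (2E,6E)-8-bromo-2,6-dimethylocta-2,6-dienoate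
Product: 10 12-ethyl 1-(prop-2-en-1-yl) (6E,10E)-7,11-dimethyl-3-oxododeca-6,10-dienedioate, via acetoacetate dianion 9 (not isolated)
Conditions: NaH, THF, 0 °C; n-BuLi, 0 °C; then 7, 0 °C; aq. NH4Cl
Reagents that add atoms: none
Why: Weiler dianion alkylation: the more basic terminal carbanion displaces the allylic bromide, so the bond forms at C4–C5 and the C2 methylene stays free for the cyclization.

Step 6
Reactants: 10 12-ethyl 1-(prop-2-en-1-yl) (6E,10E)-7,11-dimethyl-3-oxododeca-6,10-dienedioate
Product: 11 rac-prop-2-en-1-yl (2S,3S)-3-bromo-2-[(3E)-5-ethoxy-4-methyl-5-oxopent-3-en-1-yl]-2-methyl-6-oxocyclohexane-1-carboxylate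
Conditions: Et2SBr·SbCl5Br (1.1 equiv), MeNO2, −25 °C, 10 min; aq. NaHCO3/Na2SO3
Reagents that add atoms: bromodiethylsulfonium bromopentachloroantimonate, CC[S+](Br)CC.Cl[Sb-](Cl)(Cl)(Cl)(Cl)Br
Why: Bromonium-initiated cation–olefin cyclization ended by the enol of the β-keto ester: Br+ goes to C6=C7, the only electron-rich alkene (enoate and allyl ester are deactivated), and C2 attacks tertiary C7 anti to bromine through a chair, which places bromine equatorial and cis to the C7 methyl. The product is racemic, and the C2 epimers and enol converge in step 7.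

Step 7
Reactants: 11 rac-prop-2-en-1-yl (2S,3S)-3-bromo-2-[(3E)-5-ethoxy-4-methyl-5-oxopent-3-en-1-yl]-2-methyl-6-oxocyclohexane-1-carboxylate
Product: 13 rac-ethyl (2E)-5-[(1S,6S)-6-bromo-1-methyl-2-methylidene-3-oxocyclohexyl]-2-methylpent-2-enoate, via keto acid 12 (not isolated)
Conditions: Pd(PPh3)4 (5 mol %), morpholine (1.1 equiv), THF, 0 °C; then 37% aq. CH2O, Et2NH (0.3 equiv), 0 to 40 °C
Reagents that add atoms: formaldehyde, C=O
Why: Zerovalent palladium ionizes the allyl ester and morpholine traps the allyl group; the β-keto acid then undergoes the decarboxylative Mannich reaction, and loss of CO2 and amine leaves the methylene (C1) on C2, the site fixed by the carboxyl group.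

Step 8
Reactants: 13 rac-ethyl (2E)-5-[(1S,6S)-6-bromo-1-methyl-2-methylidene-3-oxocyclohexyl]-2-methylpent-2-enoate
Product: 14 ethyl (2E)-5-[(2R,3R,7S,8S)-8-bromo-2,3,7-trimethyl-6-methylidene-1,4-dioxaspiro[4.5]decan-7-yl]-2-methylpent-2-enoate
Conditions: (2R,3R)-butane-2,3-diol, i-PrOSiMe3, Me3SiOTf (10 mol %), CH2Cl2, −20 °C; pyridine; chromatography on silica
Reagents that add atoms: (2R,3R)-butane-2,3-diol, C[C@@H](O)[C@@H](C)O
Why: Silyl-triflate-catalysed (Noyori-type) ketalization masks the C3 ketone under conditions too mild to isomerize the exocyclic enone. The C2-symmetric diol creates no new stereocentre and converts the two enantiomers of 13 into diastereomeric ketals that should be separable by chromatography (resolution); the (7S,8S)-diastereomer 14 is kept and its configuration is to be secured by crystallography using the bromine atom.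

Step 9
Reactants: 14 ethyl (2E)-5-[(2R,3R,7S,8S)-8-bromo-2,3,7-trimethyl-6-methylidene-1,4-dioxaspiro[4.5]decan-7-yl]-2-methylpent-2-enoate
Product: 15 (2E)-5-[(2R,3R,7S,8S)-8-bromo-2,3,7-trimethyl-6-methylidene-1,4-dioxaspiro[4.5]decan-7-yl]-2-methylpent-2-en-1-ol
Conditions: i-Bu2AlH (2.5 equiv), CH2Cl2, −78 °C; aq. KNaC4H4O6
Reagents that add atoms: none
Why: 1,2-Reduction of the enoate to the allylic alcohol; the ketal and the hindered secondary bromide should be inert at −78 °C.

Step 10
Reactants: 15 (2E)-5-[(2R,3R,7S,8S)-8-bromo-2,3,7-trimethyl-6-methylidene-1,4-dioxaspiro[4.5]decan-7-yl]-2-methylpent-2-en-1-ol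
Product: 17 (2R,3R,7S,8S)-8-bromo-7-[(3E)-5-bromo-4-methylpent-3-en-1-yl]-2,3,7-trimethyl-6-methylidene-1,4-dioxaspiro[4.5]decane, via allylic mesylate 16 (not isolated)
Conditions: MsCl, Et3N, THF, −40 °C; then LiBr, THF, 0 °C
Reagents that add atoms: lithium bromide, [Li+].[Br-]
Why: Mesylation and SN2 displacement by bromide under buffered conditions that spare the ketal; the primary allylic centre reacts without transposition.

Step 11
Reactants: 18 3-hydroxy-3-methylbutan-2-one
Product: 19 3-methyl-3-(trimethylsilyloxy)butan-2-one
Conditions: Me3SiCl, imidazole, DMF, 0 °C to rt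
Reagents that add atoms: chlorotrimethylsilane, C[Si](C)(C)Cl
Why: O-Silylation of the tertiary α-hydroxy ketone with the small trimethylsilyl group, which keeps the hydroxyl from quenching the enolate in step 12 and comes off under mild methanolysis later.

Step 12
Reactants: 17 (2R,3R,7S,8S)-8-bromo-7-[(3E)-5-bromo-4-methylpent-3-en-1-yl]-2,3,7-trimethyl-6-methylidene-1,4-dioxaspiro[4.5]decane; 19 3-methyl-3-(trimethylsilyloxy)butan-2-one
Product: 21 (6E)-9-[(2R,3R,7S,8S)-8-bromo-2,3,7-trimethyl-6-methylidene-1,4-dioxaspiro[4.5]decan-7-yl]-2,6-dimethyl-2-(trimethylsilyloxy)non-6-en-3-one, via lithium enolate 20 (not isolated)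
Conditions: 19 (2 equiv), LiN(i-Pr)2, THF, −78 °C; then 17, DMPU, −78 to −20 °C
Reagents that add atoms: none
Why: Ketone enolate alkylation forms C12–C13; ketone 19 can enolize only toward its methyl group, excess enolate suppresses dialkylation, and the neopentyl ring bromide is inert to SN2.

Step 13
Reactants: 21 (6E)-9-[(2R,3R,7S,8S)-8-bromo-2,3,7-trimethyl-6-methylidene-1,4-dioxaspiro[4.5]decan-7-yl]-2,6-dimethyl-2-(trimethylsilyloxy)non-6-en-3-one
Product: 23 (3S,6E)-9-[(2R,3R,7S,8S)-8-bromo-2,3,7-trimethyl-6-methylidene-1,4-dioxaspiro[4.5]decan-7-yl]-2,6-dimethylnon-6-ene-2,3-diol, via silyl ether 22 (not isolated)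
Conditions: (R)-2-methyl-CBS-oxazaborolidine (0.2 equiv), catecholborane, toluene, −78 °C; MeOH; then K2CO3 (cat.), MeOH, rt
Reagents that add atoms: none
Why: Corey–Bakshi–Shibata reduction: the catalyst distinguishes the fully substituted C(CH3)2OSiMe3 group from the CH2 chain and the (R)-catalyst should deliver hydride to give 14S. Catecholborane does not hydroborate the alkenes at −78 °C, and methanolysis then removes the trimethylsilyl group.

Step 14
Reactants: 24 methyl 4-hydroxy-3-iodobenzoate
Product: 25 methyl 3-iodo-4-(methoxymethoxy)benzoate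
Conditions: MOMCl, i-Pr2NEt, CH2Cl2, 0 °C to rt
Reagents that add atoms: chloromethyl methyl ether, COCCl
Why: O-Alkylation of the phenol gives a small acetal ether that tolerates base, borane and palladium and is removed by the same acid as the ketal.

Step 15
Reactants: 25 methyl 3-iodo-4-(methoxymethoxy)benzoate
Product: 26 3-iodo-4-(methoxymethoxy)benzoic acid
Conditions: LiOH, THF/MeOH/H2O, rt; cold 1 M HCl to pH 4
Reagents that add atoms: lithium hydroxide, [Li+].[OH-]
Why: Saponification; the methoxymethyl ether is stable to base and to brief cold acidification.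

Step 16
Reactants: 23 (3S,6E)-9-[(2R,3R,7S,8S)-8-bromo-2,3,7-trimethyl-6-methylidene-1,4-dioxaspiro[4.5]decan-7-yl]-2,6-dimethylnon-6-ene-2,3-diol; 26 3-iodo-4-(methoxymethoxy)benzoic acid
Product: 27 (3S,6E)-9-[(2R,3R,7S,8S)-8-bromo-2,3,7-trimethyl-6-methylidene-1,4-dioxaspiro[4.5]decan-7-yl]-2-hydroxy-2,6-dimethylnon-6-en-3-yl 3-iodo-4-(methoxymethoxy)benzoate
Conditions: EDC·HCl, DMAP, CH2Cl2, 0 °C to rt
Reagents that add atoms: none
Why: Steglich esterification; only the secondary C14 hydroxyl is acylated because the tertiary C15 hydroxyl is too hindered, and C14 is not touched at carbon.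

Step 17
Reactants: 27 (3S,6E)-9-[(2R,3R,7S,8S)-8-bromo-2,3,7-trimethyl-6-methylidene-1,4-dioxaspiro[4.5]decan-7-yl]-2-hydroxy-2,6-dimethylnon-6-en-3-yl 3-iodo-4-(methoxymethoxy)benzoate
Product: 29 macrocyclic benzoate (C1–C5′ closed; C3 as (4R,5R)-4,5-dimethyl-1,3-dioxolane; 10E-alkene; aryl methoxymethyl ether; 2S,6S,7S,14S), via alkylborane 28 (not isolated)
Conditions: 9-BBN (3 equiv), THF, rt to 40 °C; H2O; then added over 12 h to PdCl2(dppf) (20 mol %), AsPh3 (40 mol %), Cs2CO3 (3 equiv), DMF/THF/H2O, 50 °C, final 1 mM
Reagents that add atoms: none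
Why: 9-BBN adds syn across the exocyclic C1=C2 alkene, boron on terminal C1 and hydrogen on C2, to give 28. Zerovalent palladium formed from PdCl2(dppf) inserts into the aryl C–I bond, the base-activated borate transfers the C1 alkyl group to palladium, and reductive elimination forms C1–C5′. This is a B-alkyl Suzuki–Miyaura macrocyclization, a known way of closing large rings after hydroboration of a terminal alkene. The 15-membered ring closes end-to-end by reductive elimination from a 16-membered aryl(alkyl)palladacycle; slow addition at high dilution disfavours oligomers, and the rigid benzoate and (E)-alkene lower the entropic cost. C2 is controlled by ring A: in the chair with equatorial bromine the C7 methyl and one ketal oxygen are axial on the same face beside C2, so the borane approaches the opposite face, hydrogen enters axially, and C1 ends equatorial and cis to the methyl. Site selectivity in the hydroboration rests on the much higher rate of 9-BBN with 1,1-disubstituted than with trisubstituted alkenes, with ester and aryl iodide inert and the C15 hydroxyl merely consuming one B–H. In the coupling the aryl iodide undergoes oxidative addition far faster than the hindered secondary alkyl bromide, and the primary C1–B bond transmetallates under the dppf ligand without competitive β-hydride loss. A minor C2 epimer can still equilibrate at the ketone stage in step 18.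

Step 18
Reactants: 29 macrocyclic benzoate (C3 dimethyldioxolane; aryl methoxymethyl ether)
Product: 30 10,11-deoxy-20-nor-3-oxobromophycolide F (macrocyclic C3 ketone; free phenol; 10E-alkene; 2S,6S,7S,14S)
Conditions: 3 M aq. HCl/THF (1:3), 40 °C
Reagents that add atoms: water, O
Why: Acid-catalysed acetal hydrolysis removes the dioxolane and the methoxymethyl ether together. The liberated ketone lets C2 equilibrate through its enol toward the epimer with C1 and C8 both equatorial, while the trisubstituted alkene, the ester and the bromide should withstand dilute aqueous acid.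

Step 19
Reactants: 30 10,11-deoxy-20-nor-3-oxobromophycolide F
Product: 31 10,11-deoxybromophycolide F (10E-alkene; 2R,6S,7S,14S)
Conditions: Zn, CH2Br2, TiCl4, THF, 0 °C to rt (reagent preformed, excess); then 30, CH2Cl2, rt
Reagents that add atoms: dibromomethane, BrCBr
Why: Takai–Lombardo methylenation: the non-basic titanium–methylene reagent converts hindered, enolizable ketones without epimerizing C2 and does not attack the benzoate; excess reagent covers the phenol and the tertiary alcohol.

Step 20
Reactants: 31 10,11-deoxybromophycolide F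
Product: 32 bromophycolide F
Conditions: L-fructose-derived ketone (ent-Shi ketone, 0.5 equiv), KHSO5 (as 2KHSO5·KHSO4·K2SO4), K2CO3 buffer pH 9–10, n-Bu4NHSO4, MeCN/CH2(OMe)2/H2O, 0 °C
Reagents that add atoms: potassium peroxymonosulfate, [K+].[O-]S(=O)(=O)OO
Why: Shi epoxidation: the chiral dioxirane transfers oxygen through a spiro transition state, and the L-series catalyst should give the (10S,11S)-epoxide from the (E)-alkene. The trisubstituted C10=C11 alkene is more electron-rich and more accessible than the hindered 1,1-disubstituted C3=C20 alkene.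

## Compound list

1 | geranyl acetate | CC(C)=CCC/C(C)=C/COC(C)=O | starting material
2 | (2E)-5-(5,5-dimethyl-1,2,4-trioxolan-3-yl)-3-methylpent-2-en-1-yl acetate (secondary ozonide) | CC(=O)OC/C=C(C)/CCC1OOC(C)(C)O1 | intermediate
3 | (2E)-3-methyl-6-oxohex-2-en-1-yl acetate | CC(=O)OC/C=C(C)/CCC=O | intermediate
4 | ethyl 2-(triphenylphosphoranylidene)propanoate | CCOC(=O)C(C)=P(c1ccccc1)(c1ccccc1)c1ccccc1 | starting material
5 | ethyl (2E,6E)-8-acetoxy-2,6-dimethylocta-2,6-dienoate | CCOC(=O)/C(C)=C/CC/C(C)=C/COC(C)=O | intermediate
6 | ethyl (2E,6E)-8-hydroxy-2,6-dimethylocta-2,6-dienoate | CCOC(=O)/C(C)=C/CC/C(C)=C/CO | intermediate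
7 | ethyl (2E,6E)-8-bromo-2,6-dimethylocta-2,6-dienoate | CCOC(=O)/C(C)=C/CC/C(C)=C/CBr | intermediate
8 | allyl acetoacetate | CC(=O)CC(=O)OCC=C | starting material
9 | sodium lithium dianion of allyl acetoacetate | [Na+].[Li+].[CH2-]C(=O)[CH-]C(=O)OCC=C | intermediate
10 | 12-ethyl 1-(prop-2-en-1-yl) (6E,10E)-7,11-dimethyl-3-oxododeca-6,10-dienedioate | C=CCOC(=O)CC(=O)CC/C=C(C)/CC/C=C(C)/C(=O)OCC | intermediate
11 | rac-prop-2-en-1-yl (2S,3S)-3-bromo-2-[(3E)-5-ethoxy-4-methyl-5-oxopent-3-en-1-yl]-2-methyl-6-oxocyclohexane-1-carboxylate (C1 epimers and enol; racemate) | O=C1CC[C@H](Br)[C@@](C)(CC/C=C(C)/C(=O)OCC)C1C(=O)OCC=C | intermediate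
12 | rac-(2S,3S)-3-bromo-2-[(3E)-5-ethoxy-4-methyl-5-oxopent-3-en-1-yl]-2-methyl-6-oxocyclohexane-1-carboxylic acid (racemate) | O=C1CC[C@H](Br)[C@@](C)(CC/C=C(C)/C(=O)OCC)C1C(=O)O | intermediate
13 | rac-ethyl (2E)-5-[(1S,6S)-6-bromo-1-methyl-2-methylidene-3-oxocyclohexyl]-2-methylpent-2-enoate (racemate) | C=C1C(=O)CC[C@H](Br)[C@@]1(C)CC/C=C(C)/C(=O)OCC | intermediate
14 | ethyl (2E)-5-[(2R,3R,7S,8S)-8-bromo-2,3,7-trimethyl-6-methylidene-1,4-dioxaspiro[4.5]decan-7-yl]-2-methylpent-2-enoate | C=C1[C@](C)(CC/C=C(C)/C(=O)OCC)[C@@H](Br)CCC12O[C@H](C)[C@@H](C)O2 | intermediate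
15 | (2E)-5-[(2R,3R,7S,8S)-8-bromo-2,3,7-trimethyl-6-methylidene-1,4-dioxaspiro[4.5]decan-7-yl]-2-methylpent-2-en-1-ol | C=C1[C@](C)(CC/C=C(C)/CO)[C@@H](Br)CCC12O[C@H](C)[C@@H](C)O2 | intermediate
16 | methanesulfonate of 15 | C=C1[C@](C)(CC/C=C(C)/COS(C)(=O)=O)[C@@H](Br)CCC12O[C@H](C)[C@@H](C)O2 | intermediate
17 | (2R,3R,7S,8S)-8-bromo-7-[(3E)-5-bromo-4-methylpent-3-en-1-yl]-2,3,7-trimethyl-6-methylidene-1,4-dioxaspiro[4.5]decane | C=C1[C@](C)(CC/C=C(C)/CBr)[C@@H](Br)CCC12O[C@H](C)[C@@H](C)O2 | intermediate
18 | 3-hydroxy-3-methylbutan-2-one | CC(=O)C(C)(C)O | starting material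
19 | 3-methyl-3-(trimethylsilyloxy)butan-2-one | CC(=O)C(C)(C)O[Si](C)(C)C | intermediate
20 | lithium 3-methyl-3-(trimethylsilyloxy)but-1-en-2-olate | [Li+].C=C([O-])C(C)(C)O[Si](C)(C)C | intermediate
21 | (6E)-9-[(2R,3R,7S,8S)-8-bromo-2,3,7-trimethyl-6-methylidene-1,4-dioxaspiro[4.5]decan-7-yl]-2,6-dimethyl-2-(trimethylsilyloxy)non-6-en-3-one | C=C1[C@](C)(CC/C=C(C)/CCC(=O)C(C)(C)O[Si](C)(C)C)[C@@H](Br)CCC12O[C@H](C)[C@@H](C)O2 | intermediate
22 | (3S,6E)-9-[(2R,3R,7S,8S)-8-bromo-2,3,7-trimethyl-6-methylidene-1,4-dioxaspiro[4.5]decan-7-yl]-2,6-dimethyl-2-(trimethylsilyloxy)non-6-en-3-ol | C=C1[C@](C)(CC/C=C(C)/CC[C@H](O)C(C)(C)O[Si](C)(C)C)[C@@H](Br)CCC12O[C@H](C)[C@@H](C)O2 | intermediate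
23 | (3S,6E)-9-[(2R,3R,7S,8S)-8-bromo-2,3,7-trimethyl-6-methylidene-1,4-dioxaspiro[4.5]decan-7-yl]-2,6-dimethylnon-6-ene-2,3-diol | C=C1[C@](C)(CC/C=C(C)/CC[C@H](O)C(C)(C)O)[C@@H](Br)CCC12O[C@H](C)[C@@H](C)O2 | intermediate
24 | methyl 4-hydroxy-3-iodobenzoate | COC(=O)c1ccc(O)c(I)c1 | starting material
25 | methyl 3-iodo-4-(methoxymethoxy)benzoate | COCOc1ccc(C(=O)OC)cc1I | intermediate
26 | 3-iodo-4-(methoxymethoxy)benzoic acid | COCOc1ccc(C(=O)O)cc1I | intermediate
27 | (3S,6E)-9-[(2R,3R,7S,8S)-8-bromo-2,3,7-trimethyl-6-methylidene-1,4-dioxaspiro[4.5]decan-7-yl]-2-hydroxy-2,6-dimethylnon-6-en-3-yl 3-iodo-4-(methoxymethoxy)benzoate | C=C1[C@](C)(CC/C=C(C)/CC[C@@H](C(C)(C)O)OC(=O)c3ccc(OCOC)c(I)c3)[C@@H](Br)CCC12O[C@H](C)[C@@H](C)O2 | intermediate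
28 | C1 alkylborane of 27: 6-[(9-borabicyclo[3.3.1]nonan-9-yl)methyl] in place of 6-methylidene, (6S), C2–H trans to the C7 methyl | C12(O[C@H](C)[C@@H](C)O1)CC[C@H](Br)[C@@](C)(CC/C=C(C)/CC[C@@H](C(C)(C)O)OC(=O)c3ccc(OCOC)c(I)c3)[C@@H]2CB4C5CCCC4CCC5 | intermediate
29 | macrocyclic benzoate: C1–C5′ closed, C3 as (4R,5R)-4,5-dimethyl-1,3-dioxolane, (10E)-alkene, aryl methoxymethyl ether, free C15 hydroxyl; (2S,6S,7S,14S) | C12(O[C@H](C)[C@@H](C)O1)CC[C@H](Br)[C@@]3(C)CC/C=C(C)/CC[C@@H](C(C)(C)O)OC(=O)c4ccc(OCOC)c(c4)C[C@H]23 | intermediate
30 | 10,11-deoxy-20-nor-3-oxobromophycolide F: macrocyclic C3 ketone, free phenol, (10E)-alkene; (2S,6S,7S,14S) | O=C1CC[C@H](Br)[C@@]2(C)CC/C=C(C)/CC[C@@H](C(C)(C)O)OC(=O)c3ccc(O)c(c3)C[C@H]12 | intermediate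
31 | 10,11-deoxybromophycolide F: (10E)-alkene; (2R,6S,7S,14S) | C=C1CC[C@H](Br)[C@@]2(C)CC/C=C(C)/CC[C@@H](C(C)(C)O)OC(=O)c3ccc(O)c(c3)C[C@H]12 | intermediate
32 | bromophycolide F (2R,6S,7S,10S,11S,14S) | C=C1CC[C@H](Br)[C@@]2(C)CC[C@@H]3O[C@@]3(C)CC[C@@H](C(C)(C)O)OC(=O)c3ccc(O)c(c3)C[C@H]12 | target

## Step count and risk

Total: 20 steps. Longest linear sequence: 17 steps (steps 1–10, 12, 13 and 16–20); step 11 prepares ketone 19 and steps 14–15 prepare acid 26.

**Step 17 (key step).** The most likely failure is slow transmetallation of the β-branched primary alkylborane, whose neighbours are a quaternary carbon and a ketal carbon; at the dilution needed, protodeboronation and intermolecular coupling could then overtake ring closure. Lesser concerns are partial hydroboration of C10=C11 and incomplete facial selectivity if the ring A chair with axial bromine takes part. The fallback keeps the same bond and reaction but closes the ring elsewhere. Starting from diol 23 and iodide 25, 23 is hydroborated with 9-BBN and coupled intermolecularly with 25 at normal concentration (PdCl2(dppf), Cs2CO3) to give the seco methyl ester F1. Saponification with LiOH gives the seco acid F2, and Yamaguchi macrolactonization at the secondary C14 hydroxyl returns to the route at 29.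

**Step 6.** The keto ester may cyclize through its carbonyl oxygen to a cyclic enol ether, or be brominated at C2, instead of forming the C2–C7 bond. The fallback starts from 10 and separates ring closure from bromination. Hg(OTf)2 with PhNMe2 in MeNO2 at −20 °C, followed by aqueous KBr, should close the ring through a reversibly formed mercurinium ion that the keto ester carbon captures, giving the C6 bromomercurio keto ester F3. Bromodemercuration with Br2 and LiBr in pyridine under O2, conditions that favour electrophilic cleavage with retention at C6, returns to the route at 11.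

**Step 7.** Decarboxylation of keto acid 12 may run ahead of C–C bond formation at the crowded C2, leaving the plain ketone, which cannot be methylenated regioselectively; amine may also add to the enone. The fallback starts from 11 and attaches C1 before CO2 is lost. Aldol reaction with aq. CH2O/KHCO3 gives the hydroxymethyl keto ester F4 and acetylation gives the acetate F5. Pd(OAc)2/PPh3 in MeCN then effects decarboxylation with loss of acetate (Tsuji reaction) and returns to the route at 13.

**Step 8.** The two diastereomeric ketals formed from racemic 13 may co-elute, and the diol may add to the enone in conjugate fashion. The fallback starts from 13 and resolves before ketalization. Reduction with (S)-2-methyl-CBS-oxazaborolidine and catecholborane converts the two enantiomers under reagent control into diastereomeric allylic alcohols, from which the (1S,3R,6S)-alcohol F6 is isolated by chromatography. Dess–Martin oxidation gives the single-enantiomer enone F7, and ketalization as in step 8 returns to the route at 14 without a diastereomer to remove.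

**Step 20.** At the pH of the epoxidation the phenol is largely ionized and may be oxidized by the dioxirane; the facial preference of the macrocycle may oppose the catalyst; and excess oxidant may reach C3=C20. The fallback starts from 31: silylation with i-Pr3SiCl/imidazole gives the aryl silyl ether F8, epoxidation under the same catalyst gives the silyl ether of the target F9, and n-Bu4NF buffered with AcOH returns to the route at 32.

## Further compounds

F1 | step 17 | seco methyl ester: ring A ketal with C2–CH2–aryl (aryl = 5-methoxycarbonyl-2-(methoxymethoxy)phenyl) and the (3S)-2,3-diol chain | C12(O[C@H](C)[C@@H](C)O1)CC[C@H](Br)[C@@](C)(CC/C=C(C)/CC[C@H](O)C(C)(C)O)[C@@H]2Cc3cc(C(=O)OC)ccc3OCOC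
F2 | step 17 | seco acid corresponding to F1 | C12(O[C@H](C)[C@@H](C)O1)CC[C@H](Br)[C@@](C)(CC/C=C(C)/CC[C@H](O)C(C)(C)O)[C@@H]2Cc3cc(C(=O)O)ccc3OCOC
F3 | step 6 | rac-prop-2-en-1-yl (2S,3S)-3-(bromomercurio)-2-[(3E)-5-ethoxy-4-methyl-5-oxopent-3-en-1-yl]-2-methyl-6-oxocyclohexane-1-carboxylate | O=C1CC[C@H]([Hg]Br)[C@@](C)(CC/C=C(C)/C(=O)OCC)C1C(=O)OCC=C
F4 | step 7 | rac-prop-2-en-1-yl (2S,3S)-3-bromo-2-[(3E)-5-ethoxy-4-methyl-5-oxopent-3-en-1-yl]-1-(hydroxymethyl)-2-methyl-6-oxocyclohexane-1-carboxylate | O=C1CC[C@H](Br)[C@@](C)(CC/C=C(C)/C(=O)OCC)C1(CO)C(=O)OCC=C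
F5 | step 7 | acetate of F4 | O=C1CC[C@H](Br)[C@@](C)(CC/C=C(C)/C(=O)OCC)C1(COC(C)=O)C(=O)OCC=C
F6 | step 8 | ethyl (2E)-5-[(1S,3R,6S)-6-bromo-3-hydroxy-1-methyl-2-methylidenecyclohexyl]-2-methylpent-2-enoate | C=C1[C@H](O)CC[C@H](Br)[C@@]1(C)CC/C=C(C)/C(=O)OCC
F7 | step 8 | ethyl (2E)-5-[(1S,6S)-6-bromo-1-methyl-2-methylidene-3-oxocyclohexyl]-2-methylpent-2-enoate (single enantiomer of 13) | C=C1C(=O)CC[C@H](Br)[C@@]1(C)CC/C=C(C)/C(=O)OCC
F8 | step 20 | aryl triisopropylsilyl ether of 31 | C=C1CC[C@H](Br)[C@@]2(C)CC/C=C(C)/CC[C@@H](C(C)(C)O)OC(=O)c3ccc(O[Si](C(C)C)(C(C)C)C(C)C)c(c3)C[C@H]12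
F9 | step 20 | aryl triisopropylsilyl ether of bromophycolide F | C=C1CC[C@H](Br)[C@@]2(C)CC[C@@H]3O[C@@]3(C)CC[C@@H](C(C)(C)O)OC(=O)c3ccc(O[Si](C(C)C)(C(C)C)C(C)C)c(c3)C[C@H]12
A1 | alternative 1 | 19-membered macrolactone with (2E)- and (6E)-alkenes, 10,11-diol acetonide and phenol acetate | C1/C=C(C)/CC/C=C(C)/CC[C@H]2OC(C)(C)O[C@@]2(C)CC[C@@H](C(C)(C)O)OC(=O)c2ccc(OC(C)=O)c1c2
A2 | alternative 1 | bromophycolide F skeleton as 10,11-diol acetonide and phenol acetate | C=C1CC[C@H](Br)[C@@]2(C)CC[C@H]3OC(C)(C)O[C@@]3(C)CC[C@@H](C(C)(C)O)OC(=O)c3ccc(OC(C)=O)c(c3)C[C@H]12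
A3 | alternative 2 | seco coumalate ester on O14 with triisopropylsiloxyalkyne on C1 (C15 triethylsilyl ether) | C=C1CC[C@H](Br)[C@@](C)(CC[C@@H]2O[C@@]2(C)CC[C@@H](C(C)(C)O[Si](CC)(CC)CC)OC(=O)c2ccc(=O)oc2)[C@@H]1CC#CO[Si](C(C)C)(C(C)C)C(C)C
A4 | alternative 2 | bromophycolide F bis-silyl ether (aryl triisopropylsilyl, C15 triethylsilyl) | C=C1CC[C@H](Br)[C@@]2(C)CC[C@@H]3O[C@@]3(C)CC[C@@H](C(C)(C)O[Si](CC)(CC)CC)OC(=O)c3ccc(O[Si](C(C)C)(C(C)C)C(C)C)c(c3)C[C@H]12
A5 | alternative 3 | seco ring A β-keto allyl ester with 3-(acetoxymethyl)-4-hydroxybenzoate on O14 | O=C1CC[C@H](Br)[C@@](C)(CC[C@@H]2O[C@@]2(C)CC[C@@H](C(C)(C)O)OC(=O)c2ccc(O)c(COC(C)=O)c2)C1C(=O)OCC=C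
A6 | alternative 3 | macrocyclic C3 ketone with allyl ester on the quaternary C2 | O=C1CC[C@H](Br)[C@@]2(C)CC[C@@H]3O[C@@]3(C)CC[C@@H](C(C)(C)O)OC(=O)c3ccc(O)c(c3)C[C@]12C(=O)OCC=C
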